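Starting material cannot vanish into nothing, yet by 3.00 min the delta run has lost 21.0 % of its charge and shows 9.4 % of target, so we take it that target is consumed further as it forms.

| flask | starting material | gas phase | free catalyst | remark | time |
|---|---|---|---|---|---|
| eta | 0.052 M | 3.1 mM (held) | 0.49 mM | run made earlier |  |
| epsilon | 0.052 M | 3.1 mM (held) | 0.74 mM | run made earlier |  |
| delta | 0.10 M | 3.1 mM (held) | 0.99 mM | run made earlier |  |
| flask | 0.052 M | 3.1 mM (held) | 0.99 mM |  | 2.5 min |

| run | time / min | target / % | starting material / % |
|---|---|---|---|
| eta | 0.250 | 1.3 | 97.5 |
| eta | 0.500 | 4.8 | 95.6 |
| eta | 1.33 | 6.5 | 91.8 |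
| eta | 3.00 | 8.0 | 83.8 |
| epsilon | 0.417 | 3.9 | 94.8 |
| epsilon | 1.00 | 6.6 | 89.6 |
| epsilon | 2.00 | 9.1 | 85.9 |
| epsilon | 3.00 | 8.9 | 80.3 |
| delta | 0.833 | 5.8 | 92.2 |
| delta | 1.50 | 7.3 | 85.9 |
| delta | 2.50 | 7.8 | 80.7 |
| delta | 3.00 | 9.4 | 79.0 |

(each reading ± 1 percentage point)

- what was read earlier has a scatter of 1 percentage point, one standard deviation
- at the start none of the gas phase is in solution

- the target standing at 2.5 min, as a percentage of the starting material charged
- concentration of dissolved gas in solution at 2.5 min, in percent of saturation

Suppose that making target and losing it draw on the same partners, so that target, concentration for concentration, goes s times as fast as starting material is converted: the loss ratio, or selectivity factor. If target stood still, s would be [starting material]/[target]. Pooling the last readings of the three runs, 81.0 % left against 8.77 % of target, gives 9.24.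

Delta matches the flask in free catalyst but has twice its charge, so delta's 80.7 % at 2.50 min is a stand-in for the flask's starting material, not a measure of it. Dividing it by the ratio gives 8.73 % of target.

The weak link is the standing still, since delta's target still read 7.8 % and then 9.4 %. So we drop it: with s constant, a fraction a of starting material left carries a target fraction of a minus a to the power s, all over s less one, on our supposition whatever catalyst and gas do. Reading this curve back twice through the pooled point gives s = 8.38, and the stand-in then gives 8.69 %. That is our number; for the gas we commit to none.

The forecast gave 8.8 % and 78 %, holding that “Target plateaus near 8–9% in every run, regardless of catalyst”.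

The flask gives 9.57 % of target, with dissolved gas at 91.2 % of saturation.

    dissolved gas + free catalyst + target → free catalyst + over-reaction product (k = 7100 /M²/s)
    2 free catalyst → spent catalyst (k = 5.10 /M/s)
    starting material + dissolved gas + free catalyst → free catalyst + target (k = 960 /M²/s)
    gas phase ⇌ dissolved gas, rate k4*(csat - [dissolved gas]) (kL = 0.310 /s)

At 2.50 min dissolved gas is used 1.1 times as fast by the step making target as by the step turning target into over-reaction product, so making barely outruns losing. With the flask's 79.5 % of starting material left, s gives 8.79 %. A neighbour flask with 4.0 × 10⁻⁴ M of free catalyst keeps 88.0 % of its starting material, for which s gives 7.28 %; computed, it stands at 7.68 %.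

The readings stem from a simulated flask for substances that don't exist; the scatter is artificial.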